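**Retrosynthetic overview**
- Target ⇐ 3'-O-benzyl flavone by hydrogenolysis of the benzyl ether (last step).
- Ring C (pyranone, formed last) ⇐ iodine/DMSO oxidative cyclisation of a 2'-hydroxychalcone that already carries rings A and B.
- Chalcone ⇐ Claisen–Schmidt aldol condensation (key C–C bond) of the ring A acetophenone with the ring B benzaldehyde.
- Ring A ketone ⇐ C-acetylation of 3,4,5-trimethoxyphenol.
- Ring B aldehyde ⇐ 2,3,4-trimethoxybenzaldehyde: ortho-demethylation, benzylation, Dakin oxidation, ortho-formylation, methylation.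

Assumption: the target is achiral (no stereocentre), so there is no enantiomer to control; the only stereo-element in the route is the E double bond of the chalcone, which is consumed on cyclisation.

**Route**

Step 1
Reactants: 1 3,4,5-trimethoxyphenol
Product: 3 1-(6-hydroxy-2,3,4-trimethoxyphenyl)ethan-1-one, via difluoroboron chelate 2 (not isolated)
Conditions: AcOH, BF3·OEt2 (3 equiv), 90 °C, 2 h; then H2O/EtOH, 60 °C
Reagents that add atoms: acetic acid, CC(=O)O
Why: Friedel–Crafts (Fries-type) C-acylation ortho to the phenol of a strongly activated ring whose two ortho positions are equivalent, so one regioisomer forms; the ketone is held as its BF2 chelate (no over-acylation) and released on hydrolysis.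

Step 2
Reactants: 4 2,3,4-trimethoxybenzaldehyde
Product: 6 2-hydroxy-3,4-dimethoxybenzaldehyde, via aryloxydichloroborane 5 (not isolated)
Conditions: BCl3 (1.1 equiv), CH2Cl2, 0 °C to rt; then H2O
Reagents that add atoms: none
Why: Chelation-controlled Lewis acid ether cleavage; BCl3 bound to the aldehyde oxygen cleaves only the methyl ether ortho to CHO and leaves the 3- and 4-OMe groups intact.

Step 3
Reactants: 6 2-hydroxy-3,4-dimethoxybenzaldehyde
Product: 7 2-(benzyloxy)-3,4-dimethoxybenzaldehyde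
Conditions: BnBr (1.2 equiv), K2CO3, DMF, 60 °C
Reagents that add atoms: benzyl bromide, BrCc1ccccc1
Why: Williamson ether synthesis on the only phenol present; the benzyl group marks the oxygen that becomes the free 3'-OH of the target.

Step 4
Reactants: 7 2-(benzyloxy)-3,4-dimethoxybenzaldehyde
Product: 9 2-(benzyloxy)-3,4-dimethoxyphenol, via aryl formate 8 (not isolated)
Conditions: mCPBA (1.3 equiv), CH2Cl2, 0 °C to rt; NaHCO3 wash; then K2CO3 (0.2 equiv), MeOH, rt
Reagents that add atoms: mCPBA (3-chloroperoxybenzoic acid), OOC(=O)c1cccc(Cl)c1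
Why: Dakin-type Baeyer–Villiger oxidation; the electron-rich aryl group (ortho- and para-alkoxy) migrates in preference to hydride, and the formate is removed by mild methanolysis.

Step 5
Reactants: 9 2-(benzyloxy)-3,4-dimethoxyphenol
Product: 11 3-(benzyloxy)-2-hydroxy-4,5-dimethoxybenzaldehyde, via salicyl alcohol 10 (not isolated)
Conditions: MgCl2 (anhydrous, 2 equiv), Et3N (4 equiv), (CH2O)n (6 equiv), MeCN, reflux; then 1 M HCl
Reagents that add atoms: formaldehyde (as paraformaldehyde), C=O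
Why: Casnati–Skattebøl magnesium-mediated ortho-formylation; the magnesium phenoxide delivers formaldehyde only ortho to oxygen, C6 is the single free ortho position, and the benzylic alkoxide is oxidised in situ by hydride transfer to a second formaldehyde.

Step 6
Reactants: 11 3-(benzyloxy)-2-hydroxy-4,5-dimethoxybenzaldehyde
Product: 12 3-(benzyloxy)-2,4,5-trimethoxybenzaldehyde
Conditions: MeI (2 equiv), K2CO3, DMF, 40 °C
Reagents that add atoms: iodomethane, CI
Why: Williamson O-methylation of the only free phenol completes the ring B substitution pattern (2,4,5-OMe, 3-OBn).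

Step 7
Reactants: 3 1-(6-hydroxy-2,3,4-trimethoxyphenyl)ethan-1-one; 12 3-(benzyloxy)-2,4,5-trimethoxybenzaldehyde
Product: 14 (E)-3-[3-(benzyloxy)-2,4,5-trimethoxyphenyl]-1-(6-hydroxy-2,3,4-trimethoxyphenyl)prop-2-en-1-one, via racemic aldol adduct 13 (not isolated)
Conditions: KOH (50% aq., excess), EtOH, rt, 48 h; then cold 1 M HCl
Reagents that add atoms: none
Why: Claisen–Schmidt (crossed aldol) condensation of the methyl ketone enolate with a non-enolisable aldehyde; E1cB dehydration removes the aldol stereocentre and gives the thermodynamically favoured E-enone.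

Step 8
Reactants: 14 (E)-3-[3-(benzyloxy)-2,4,5-trimethoxyphenyl]-1-(6-hydroxy-2,3,4-trimethoxyphenyl)prop-2-en-1-one
Product: 16 2-[3-(benzyloxy)-2,4,5-trimethoxyphenyl]-5,6,7-trimethoxy-4H-chromen-4-one, via racemic flavanone 15 (not isolated)
Conditions: I2 (10 mol %), DMSO, 130 °C, 3 h; then aq. Na2S2O3
Reagents that add atoms: none
Why: Iodine/DMSO oxidative cyclisation; intramolecular oxa-Michael addition of the single 2'-OH gives the flavanone, which is dehydrogenated by α-iodination and HI elimination while DMSO reoxidises HI, so the transient C2 stereocentre disappears.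

Step 9
Reactants: 16 2-[3-(benzyloxy)-2,4,5-trimethoxyphenyl]-5,6,7-trimethoxy-4H-chromen-4-one
Product: 17 Agecorynin G, 2-(3-hydroxy-2,4,5-trimethoxyphenyl)-5,6,7-trimethoxy-4H-chromen-4-one
Conditions: H2 (1 atm), 10% Pd/C, EtOAc/MeOH, rt
Reagents that add atoms: none
Why: Catalytic hydrogenolysis of the benzyl ether under neutral conditions that leave the six methyl ethers and the chromone untouched; no stereocentre is involved.

**Compound list**

1 | 3,4,5-trimethoxyphenol | COc1cc(O)cc(OC)c1OC | starting material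
2 | difluoroboron chelate of ketone 3 (2,2-difluoro-5,6,7-trimethoxy-4-methyl-1,3,2-benzodioxaborinine, O→B dative form; not isolated) | CC1=[O+][B-](F)(F)Oc2cc(OC)c(OC)c(OC)c12 | intermediate
3 | 1-(6-hydroxy-2,3,4-trimethoxyphenyl)ethan-1-one | CC(=O)c1c(O)cc(OC)c(OC)c1OC | intermediate
4 | 2,3,4-trimethoxybenzaldehyde | COc1ccc(C=O)c(OC)c1OC | starting material
5 | dichloro(6-formyl-2,3-dimethoxyphenoxy)borane (not isolated) | COc1ccc(C=O)c(OB(Cl)Cl)c1OC | intermediate
6 | 2-hydroxy-3,4-dimethoxybenzaldehyde | COc1ccc(C=O)c(O)c1OC | intermediate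
7 | 2-(benzyloxy)-3,4-dimethoxybenzaldehyde | COc1ccc(C=O)c(OCc2ccccc2)c1OC | intermediate
8 | 2-(benzyloxy)-3,4-dimethoxyphenyl formate (not isolated) | COc1ccc(OC=O)c(OCc2ccccc2)c1OC | intermediate
9 | 2-(benzyloxy)-3,4-dimethoxyphenol | COc1ccc(O)c(OCc2ccccc2)c1OC | intermediate
10 | 2-(benzyloxy)-6-(hydroxymethyl)-3,4-dimethoxyphenol (not isolated) | COc1cc(CO)c(O)c(OCc2ccccc2)c1OC | intermediate
11 | 3-(benzyloxy)-2-hydroxy-4,5-dimethoxybenzaldehyde | COc1cc(C=O)c(O)c(OCc2ccccc2)c1OC | intermediate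
12 | 3-(benzyloxy)-2,4,5-trimethoxybenzaldehyde | COc1cc(C=O)c(OC)c(OCc2ccccc2)c1OC | intermediate
13 | 3-[3-(benzyloxy)-2,4,5-trimethoxyphenyl]-3-hydroxy-1-(6-hydroxy-2,3,4-trimethoxyphenyl)propan-1-one (racemic; not isolated) | COc1cc(C(O)CC(=O)c2c(O)cc(OC)c(OC)c2OC)c(OC)c(OCc2ccccc2)c1OC | intermediate
14 | (E)-3-[3-(benzyloxy)-2,4,5-trimethoxyphenyl]-1-(6-hydroxy-2,3,4-trimethoxyphenyl)prop-2-en-1-one | COc1cc(/C=C/C(=O)c2c(O)cc(OC)c(OC)c2OC)c(OC)c(OCc2ccccc2)c1OC | intermediate
15 | 2-[3-(benzyloxy)-2,4,5-trimethoxyphenyl]-5,6,7-trimethoxy-2,3-dihydro-4H-chromen-4-one (racemic; not isolated) | COc1cc(C2CC(=O)c3c(OC)c(OC)c(OC)cc3O2)c(OC)c(OCc2ccccc2)c1OC | intermediate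
16 | 2-[3-(benzyloxy)-2,4,5-trimethoxyphenyl]-5,6,7-trimethoxy-4H-chromen-4-one | COc1cc(-c2cc(=O)c3c(OC)c(OC)c(OC)cc3o2)c(OC)c(OCc2ccccc2)c1OC | intermediate
17 | Agecorynin G, 2-(3-hydroxy-2,4,5-trimethoxyphenyl)-5,6,7-trimethoxy-4H-chromen-4-one (achiral) | COc1cc(-c2cc(=O)c3c(OC)c(OC)c(OC)cc3o2)c(OC)c(O)c1OC | target

**Step count and risk**

Total steps: 9 (step 1 for ring A, steps 2–6 for ring B, steps 7–9 after convergence).
Longest linear sequence: 8 steps (4 → 17, steps 2–9).

Steps most likely to fail: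

Step 5 (ortho-formylation). Phenol 9 is hindered and carries a chelating ortho-benzyloxy group, so the reaction may be slow or stop at alcohol 10. The fallback sets out from 9 and comes back at 12. Phenol 9 is brominated at its only free ortho position (NBS, MeCN, 0 °C) to give 2-(benzyloxy)-6-bromo-3,4-dimethoxyphenol F1, which is O-methylated (MeI, K2CO3, DMF) to 3-(benzyloxy)-1-bromo-2,4,5-trimethoxybenzene F2. Bromine–lithium exchange (n-BuLi, THF, −78 °C) gives [3-(benzyloxy)-2,4,5-trimethoxyphenyl]lithium F3, which adds to DMF to give lithium [3-(benzyloxy)-2,4,5-trimethoxyphenyl](dimethylamino)methanolate F4; aqueous NH4Cl work-up collapses this to aldehyde 12.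

Step 7 (Claisen–Schmidt condensation). Both partners are electron-rich and ortho-substituted, so conversion may be low or the aldehyde may undergo Cannizzaro reaction. The fallback sets out from 12 (used together with 3) and comes back at 16, so it also replaces step 8. Aldehyde 12 is oxidised (NaClO2, NaH2PO4, 2-methyl-2-butene, t-BuOH/H2O) to 3-(benzyloxy)-2,4,5-trimethoxybenzoic acid F5 and converted ((COCl)2, cat. DMF, CH2Cl2) into 3-(benzyloxy)-2,4,5-trimethoxybenzoyl chloride F6. Ketone 3 is deprotonated with LiN(SiMe3)2 (3.2 equiv, THF, −78 °C) to dilithium 1-(2,3,4-trimethoxy-6-oxidophenyl)ethen-1-olate F7, which is C-acylated by F6 in an intermolecular Claisen condensation. NH4Cl work-up gives 1-[3-(benzyloxy)-2,4,5-trimethoxyphenyl]-3-(6-hydroxy-2,3,4-trimethoxyphenyl)propane-1,3-dione F8, and cyclodehydration (AcOH, cat. H2SO4, 95 °C) gives flavone 16.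

Step 9 (hydrogenolysis). The benzyl ether is flanked by two methoxy groups and may cleave slowly, and long exposure can saturate the C2–C3 double bond of the chromone. The fallback sets out from 12 and comes back at 17, removing the benzyl group before any enone exists. Aldehyde 12 is hydrogenolysed (H2, 10% Pd/C, EtOAc, rt, stopped after one equivalent of H2) to 3-hydroxy-2,4,5-trimethoxybenzaldehyde F9. Condensation of F9 with 3 (KOH in excess, EtOH, rt) passes through 3-hydroxy-1-(6-hydroxy-2,3,4-trimethoxyphenyl)-3-(3-hydroxy-2,4,5-trimethoxyphenyl)propan-1-one F10 to (E)-1-(6-hydroxy-2,3,4-trimethoxyphenyl)-3-(3-hydroxy-2,4,5-trimethoxyphenyl)prop-2-en-1-one F11. Treatment with I2 (10 mol %) in DMSO at 130 °C then gives, through 2-(3-hydroxy-2,4,5-trimethoxyphenyl)-5,6,7-trimethoxy-2,3-dihydro-4H-chromen-4-one F12, the target 17 directly.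

**Further compounds**

F1 | step 5 | 2-(benzyloxy)-6-bromo-3,4-dimethoxyphenol | COc1cc(Br)c(O)c(OCc2ccccc2)c1OC
F2 | step 5 | 3-(benzyloxy)-1-bromo-2,4,5-trimethoxybenzene | COc1cc(Br)c(OC)c(OCc2ccccc2)c1OC
F3 | step 5 | [3-(benzyloxy)-2,4,5-trimethoxyphenyl]lithium | [Li]c1cc(OC)c(OC)c(OCc2ccccc2)c1OC
F4 | step 5 | lithium [3-(benzyloxy)-2,4,5-trimethoxyphenyl](dimethylamino)methanolate (racemic) | [Li+].[O-]C(N(C)C)c1cc(OC)c(OC)c(OCc2ccccc2)c1OC
F5 | step 7 | 3-(benzyloxy)-2,4,5-trimethoxybenzoic acid | OC(=O)c1cc(OC)c(OC)c(OCc2ccccc2)c1OC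
F6 | step 7 | 3-(benzyloxy)-2,4,5-trimethoxybenzoyl chloride | ClC(=O)c1cc(OC)c(OC)c(OCc2ccccc2)c1OC
F7 | step 7 | dilithium 1-(2,3,4-trimethoxy-6-oxidophenyl)ethen-1-olate | [Li+].[Li+].C=C([O-])c1c([O-])cc(OC)c(OC)c1OC
F8 | step 7 | 1-[3-(benzyloxy)-2,4,5-trimethoxyphenyl]-3-(6-hydroxy-2,3,4-trimethoxyphenyl)propane-1,3-dione | COc1cc(C(=O)CC(=O)c2c(O)cc(OC)c(OC)c2OC)c(OC)c(OCc2ccccc2)c1OC
F9 | step 9 | 3-hydroxy-2,4,5-trimethoxybenzaldehyde | COc1cc(C=O)c(OC)c(O)c1OC
F10 | step 9 | 3-hydroxy-1-(6-hydroxy-2,3,4-trimethoxyphenyl)-3-(3-hydroxy-2,4,5-trimethoxyphenyl)propan-1-one (racemic) | COc1cc(C(O)CC(=O)c2c(O)cc(OC)c(OC)c2OC)c(OC)c(O)c1OC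
F11 | step 9 | (E)-1-(6-hydroxy-2,3,4-trimethoxyphenyl)-3-(3-hydroxy-2,4,5-trimethoxyphenyl)prop-2-en-1-one | COc1cc(/C=C/C(=O)c2c(O)cc(OC)c(OC)c2OC)c(OC)c(O)c1OC
F12 | step 9 | 2-(3-hydroxy-2,4,5-trimethoxyphenyl)-5,6,7-trimethoxy-2,3-dihydro-4H-chromen-4-one (racemic) | COc1cc(C2CC(=O)c3c(OC)c(OC)c(OC)cc3O2)c(OC)c(O)c1OC
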